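**Retrosynthetic overview** (lactone numbering: O1, C2 carbonyl, C3 arylidene carbon, C4 stereocentre, C5 OCH2)
- Target ⇐ its triisopropylsilyl ether ⇐ the same lactone carrying two tert-butyl ester groups on C5. They are a removable activating pair: acidolysis, loss of CO2 and Barton reduction turn C5(CO2tBu)2 into C5H2.
- Key disconnection: the ring bond C4–C5 and, in the same operation, the CH2–aryl bond of the C4 benzyl group. This leads back to an acyclic 2-arylidenebut-3-enoyl ester of di-tert-butyl hydroxymalonate and 5-iodo-1,2,3-trimethoxybenzene (Heck arylation of the vinyl group, then ring-closing allylic alkylation on palladium).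
- Enabling feature: C4 is allylic to the exocyclic C3=CH–aryl bond, so C4–C3–CH(aryl) is a 2-acylallyl unit whose central carbon C3 carries the lactone carbonyl C2 and, through O1, C5. As an allylpalladium unit it is attacked at C4 by a C5 malonate carbanion held on O1, giving the (3E,4S) lactone.
- The dienyl ester comes from syringaldehyde (silylation, α-aldol with a crotonate dienolate, dehydration, deallylation) and di-tert-butyl bromomalonate (carboxylate O-alkylation).
- Ring order: the butyrolactone is the only ring that is formed (step 7); both benzene rings are bought.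

Key step: step 7

Remark (assumption on the chemistry): the sense of induction of the phosphoramidite in step 7 cannot be predicted with certainty; the route is written for whichever antipode of the H8-BINOL ligand gives the 4S lactone, to be identified from the first run.
Abbreviations: Ar1 = 3,5-dimethoxy-4-(triisopropylsilyloxy)phenyl; Ar2 = 3,4,5-trimethoxyphenyl.

**Step 1**
Reactants: 1 syringaldehyde (4-hydroxy-3,5-dimethoxybenzaldehyde)
Product: 2 3,5-dimethoxy-4-(triisopropylsilyloxy)benzaldehyde
Conditions: iPr3SiCl, imidazole, DMF, rt → 40 °C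
Reagents that add atoms: triisopropylsilyl chloride, CC(C)[Si](Cl)(C(C)C)C(C)C
Why: Silyl ether formation (imidazole-assisted O-silylation) masks the phenol, which would otherwise quench the dienolate in step 2, be alkylated in step 6 and attack the allylpalladium species in step 7, and the hindered silyl ether should survive the mild bases, the acid and the radical conditions that follow.

**Step 2**
Reactants: 2 3,5-dimethoxy-4-(triisopropylsilyloxy)benzaldehyde; 3 allyl (E)-but-2-enoate (allyl crotonate)
Product: 5 allyl 2-[hydroxy(Ar1)methyl]but-3-enoate (racemic; syn/anti mixture), via lithium dienolate 4 (not isolated)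
Conditions: LiN(iPr)2, THF/DMPU, −78 °C; then 2, −78 °C; aq NH4Cl at −78 °C
Reagents that add atoms: none
Why: Aldol addition of an ester dienolate: γ-deprotonation of the crotonate gives the lithium dienolate 4, which under kinetic control attacks the aldehyde through its α-carbon, so that vinyl group and carbinol sit on neighbouring carbons; the two new stereocentres are not controlled because both become sp2 in step 3.

**Step 3**
Reactants: 5 allyl 2-[hydroxy(Ar1)methyl]but-3-enoate
Product: 7 allyl (2E)-2-(Ar1-methylidene)but-3-enoate (E expected to dominate), via benzylic mesylate 6 (not isolated)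
Conditions: MsCl, Et3N, CH2Cl2, 0 °C; then DBU, 0 °C → rt
Reagents that add atoms: none
Why: Dehydration by mesylation and E1cB elimination: the α-hydrogen of 6 is ester-activated and allylic, so DBU expels mesylate to give the cross-conjugated diene, with the aryl group expected mainly trans to the ester.

**Step 4**
Reactants: 7 allyl (2E)-2-(Ar1-methylidene)but-3-enoate
Product: 8 (2E)-2-(Ar1-methylidene)but-3-enoic acid
Conditions: Pd(PPh3)4 (2 mol %), morpholine, THF, rt; aq citric acid work-up
Reagents that add atoms: none
Why: Tsuji–Trost deallylation: zerovalent palladium ionises the allyl ester to an allylpalladium carboxylate and morpholine takes up the allyl group, which frees the acid under neutral conditions that spare the diene and the aryl silyl ether.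

**Step 5**
Reactants: 9 di-tert-butyl malonate
Product: 10 di-tert-butyl 2-bromomalonate
Conditions: CBr4, DBU, THF, −78 → 0 °C
Reagents that add atoms: carbon tetrabromide, BrC(Br)(Br)Br
Why: Electrophilic α-bromination by halogen transfer from CBr4 to the DBU-generated malonate enolate gives the monobromide without acid, which the tert-butyl esters would not survive.

**Step 6**
Reactants: 8 (2E)-2-(Ar1-methylidene)but-3-enoic acid; 10 di-tert-butyl 2-bromomalonate
Product: 11 di-tert-butyl 2-{[(2E)-2-(Ar1-methylidene)but-3-enoyl]oxy}malonate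
Conditions: Cs2CO3 (0.5 equiv), DMF, rt; then 10, 0 °C → rt
Reagents that add atoms: none
Why: SN2 O-alkylation of the cesium carboxylate by the doubly activated secondary bromide (the established way to acyloxymalonates) places the future C5 on the ester oxygen as a soft pronucleophile, and the carboxylate is too weak a base to deprotonate 10 or 11.

**Step 7**
Reactants: 11 di-tert-butyl 2-{[(2E)-2-(Ar1-methylidene)but-3-enoyl]oxy}malonate; 12 5-iodo-1,2,3-trimethoxybenzene
Product: 15 (3E,4S)-5,5-bis(tert-butoxycarbonyl)-3-(Ar1-methylidene)-4-(Ar2-methyl)oxolan-2-one, via arylpalladium iodide 13 (not isolated), via allylpalladium iodide 14 (not isolated)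
Conditions: Pd2(dba)3 (2.5 mol %), H8-BINOL N,N-bis(1-phenylethyl)phosphoramidite (6 mol %; axis opposite in descriptor to both phenylethyl centres) of the hand appropriate for 4S, Cs2CO3 (1.5 equiv), THF (0.05 M), 50 °C
Reagents that add atoms: none
Why: Proposed new method: zerovalent palladium adds oxidatively to the C–I bond of 12, the arylpalladium iodide 13 carbopalladates the terminal vinyl group of 11 with the aryl group going to the CH2 terminus (Heck-type insertion), and the allylpalladium iodide 14 so formed (allyl unit C4–C3–CH(Ar1), ester carbonyl on the central carbon) is attacked at C4 by the Cs2CO3-deprotonated acyloxymalonate carbon hanging on the ester oxygen, which forms the C4–C5 bond and returns zerovalent palladium. The closest known reaction types are the palladium-catalysed arylation/allylic alkylation of 1,3-dienes by aryl iodides and malonates (enantioselective with BINOL-type phosphoramidites), the ring-closing allylic alkylation that ends palladium–trimethylenemethane (3+2) cycloadditions, and allylic alkylation by 2-acyloxy-1,3-dicarbonyl nucleophiles; new is their combination in a diene that carries the nucleophile on the ester at its 2-position. The lactone closes in the 5-exo-tet sense of a trimethylenemethane cycloaddition: C5 displaces palladium from the allyl terminus C4 on the face anti to the metal, while C3=CH(Ar1) remains exocyclic. The C4 stereocentre is set by the chiral phosphoramidite on palladium. The step needs attack at C4 and not at the benzylic terminus, which is secured by the known preference of 1-aryl-3-alkylallyl palladium complexes for attack remote from the aryl group and by the conjugation of the resulting alkene to both Ar1 and the lactone carbonyl; it also needs the E alkene, which is secured because Ar1 avoids the 2-acyl substituent of the allyl unit, as in allylic substitutions of Morita–Baylis–Hillman acetates.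

**Step 8**
Reactants: 15 (3E,4S)-5,5-bis(tert-butoxycarbonyl)-3-(Ar1-methylidene)-4-(Ar2-methyl)oxolan-2-one
Product: 17 (3E,4S)-5-carboxy-3-(Ar1-methylidene)-4-(Ar2-methyl)oxolan-2-one (mixture of C5 epimers), via geminal diacid 16 (not isolated)
Conditions: CF3CO2H/CH2Cl2 (1:4), anisole, 0 °C → rt; evaporate; toluene, 100 °C
Reagents that add atoms: none
Why: Acidolysis of both tert-butyl esters (loss of isobutene via the tert-butyl cation, anisole as cation trap) spares the lactone, the aryl silyl ether and the conjugated alkene, and the malonic-type diacid 16 then loses one CO2 thermally through the usual cyclic transition state; C4 is not enolisable and keeps its configuration, and the C5 epimer mixture is irrelevant because C5 becomes CH2 in step 9.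

**Step 9**
Reactants: 17 (3E,4S)-5-carboxy-3-(Ar1-methylidene)-4-(Ar2-methyl)oxolan-2-one
Product: 19 (3E,4S)-3-(Ar1-methylidene)-4-(Ar2-methyl)oxolan-2-one, via thiohydroxamate ester 18 (not isolated)
Conditions: 1-hydroxypyridine-2(1H)-thione, DCC, DMAP (cat.), CH2Cl2, 0 °C → rt, dark; then tBuSH, AIBN (cat.), toluene, 80 °C
Reagents that add atoms: none
Why: Barton reductive decarboxylation: the O-acyl thiohydroxamate 18 fragments in a thiyl radical chain to CO2 and the C5 radical, which is stabilised by the ring oxygen and should take a hydrogen atom from tBuSH faster than it fragments or adds to the hindered trisubstituted alkene, so that C5 becomes the required CH2 without touching C4.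

**Step 10**
Reactants: 19 (3E,4S)-3-(Ar1-methylidene)-4-(Ar2-methyl)oxolan-2-one
Product: 20 (3E,4S)-3-(4-hydroxy-3,5-dimethoxybenzylidene)-4-(3,4,5-trimethoxybenzyl)oxolan-2-one (CNP0198204.2)
Conditions: Bu4NF, AcOH, THF, 0 °C
Reagents that add atoms: none
Why: Fluoride-induced desilylation of the aryl silyl ether (Si–F bond formation), buffered by acetic acid so that the phenoxide is protonated as it forms, should leave the lactone, the E alkene and the C4 stereocentre untouched.

**Compound list**
1 | syringaldehyde (4-hydroxy-3,5-dimethoxybenzaldehyde) | COc1cc(C=O)cc(OC)c1O | starting material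
2 | 3,5-dimethoxy-4-(triisopropylsilyloxy)benzaldehyde | COc1cc(C=O)cc(OC)c1O[Si](C(C)C)(C(C)C)C(C)C | intermediate
3 | allyl (E)-but-2-enoate (allyl crotonate) | C/C=C/C(=O)OCC=C | starting material
4 | lithium 1-(allyloxy)buta-1,3-dien-1-olate (dienolate of 3) | C=CC=C([O-])OCC=C.[Li+] | intermediate
5 | allyl 2-{hydroxy[3,5-dimethoxy-4-(triisopropylsilyloxy)phenyl]methyl}but-3-enoate (racemic, syn/anti mixture) | C=CCOC(=O)C(C=C)C(O)c1cc(OC)c(O[Si](C(C)C)(C(C)C)C(C)C)c(OC)c1 | intermediate
6 | allyl 2-{(methanesulfonyloxy)[3,5-dimethoxy-4-(triisopropylsilyloxy)phenyl]methyl}but-3-enoate | C=CCOC(=O)C(C=C)C(OS(C)(=O)=O)c1cc(OC)c(O[Si](C(C)C)(C(C)C)C(C)C)c(OC)c1 | intermediate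
7 | allyl (2E)-2-{[3,5-dimethoxy-4-(triisopropylsilyloxy)phenyl]methylidene}but-3-enoate | COc1cc(/C=C(\C=C)C(=O)OCC=C)cc(OC)c1O[Si](C(C)C)(C(C)C)C(C)C | intermediate
8 | (2E)-2-{[3,5-dimethoxy-4-(triisopropylsilyloxy)phenyl]methylidene}but-3-enoic acid | COc1cc(/C=C(\C=C)C(=O)O)cc(OC)c1O[Si](C(C)C)(C(C)C)C(C)C | intermediate
9 | di-tert-butyl malonate | CC(C)(C)OC(=O)CC(=O)OC(C)(C)C | starting material
10 | di-tert-butyl 2-bromomalonate | CC(C)(C)OC(=O)C(Br)C(=O)OC(C)(C)C | intermediate
11 | di-tert-butyl 2-{[(2E)-2-{[3,5-dimethoxy-4-(triisopropylsilyloxy)phenyl]methylidene}but-3-enoyl]oxy}malonate | COc1cc(/C=C(\C=C)C(=O)OC(C(=O)OC(C)(C)C)C(=O)OC(C)(C)C)cc(OC)c1O[Si](C(C)C)(C(C)C)C(C)C | intermediate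
12 | 5-iodo-1,2,3-trimethoxybenzene | COc1cc(I)cc(OC)c1OC | starting material
13 | (3,4,5-trimethoxyphenyl)palladium iodide (divalent palladium, phosphoramidite ligand omitted) | COc1cc([Pd]I)cc(OC)c1OC | intermediate
14 | allylpalladium iodide from 13 and 11 (divalent palladium; drawn in its η1 form with palladium on C4, ligand omitted) | COc1cc(C=C(C(=O)OC(C(=O)OC(C)(C)C)C(=O)OC(C)(C)C)C([Pd]I)Cc2cc(OC)c(OC)c(OC)c2)cc(OC)c1O[Si](C(C)C)(C(C)C)C(C)C | intermediate
15 | (3E,4S)-5,5-bis(tert-butoxycarbonyl)-3-{[3,5-dimethoxy-4-(triisopropylsilyloxy)phenyl]methylidene}-4-(3,4,5-trimethoxybenzyl)oxolan-2-one | COc1cc(/C=C2/C(=O)OC(C(=O)OC(C)(C)C)(C(=O)OC(C)(C)C)[C@H]2Cc2cc(OC)c(OC)c(OC)c2)cc(OC)c1O[Si](C(C)C)(C(C)C)C(C)C | intermediate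
16 | (3E,4S)-5,5-dicarboxy-3-{[3,5-dimethoxy-4-(triisopropylsilyloxy)phenyl]methylidene}-4-(3,4,5-trimethoxybenzyl)oxolan-2-one | COc1cc(/C=C2/C(=O)OC(C(=O)O)(C(=O)O)[C@H]2Cc2cc(OC)c(OC)c(OC)c2)cc(OC)c1O[Si](C(C)C)(C(C)C)C(C)C | intermediate
17 | (3E,4S)-5-carboxy-3-{[3,5-dimethoxy-4-(triisopropylsilyloxy)phenyl]methylidene}-4-(3,4,5-trimethoxybenzyl)oxolan-2-one (C5 epimers) | COc1cc(/C=C2/C(=O)OC(C(=O)O)[C@H]2Cc2cc(OC)c(OC)c(OC)c2)cc(OC)c1O[Si](C(C)C)(C(C)C)C(C)C | intermediate
18 | 2-thioxopyridin-1(2H)-yl ester of 17 (Barton ester) | COc1cc(/C=C2/C(=O)OC(C(=O)On3ccccc3=S)[C@H]2Cc2cc(OC)c(OC)c(OC)c2)cc(OC)c1O[Si](C(C)C)(C(C)C)C(C)C | intermediate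
19 | (3E,4S)-3-{[3,5-dimethoxy-4-(triisopropylsilyloxy)phenyl]methylidene}-4-(3,4,5-trimethoxybenzyl)oxolan-2-one | COc1cc(/C=C2/C(=O)OC[C@H]2Cc2cc(OC)c(OC)c(OC)c2)cc(OC)c1O[Si](C(C)C)(C(C)C)C(C)C | intermediate
20 | (3E,4S)-3-(4-hydroxy-3,5-dimethoxybenzylidene)-4-(3,4,5-trimethoxybenzyl)oxolan-2-one (CNP0198204.2) | COc1cc(/C=C2/C(=O)OC[C@H]2Cc2cc(OC)c(OC)c(OC)c2)cc(OC)c1O | target

**Step count and risks**
Total step count: 10. Longest linear sequence: 9 steps (1, 2, 3, 4, 6, 7, 8, 9, 10); step 5 is a one-step side branch.

Step 7 (key step, proposed new method). Processes at risk: attack of the malonate carbon at the benzylic allyl terminus instead of C4; β-hydride elimination of the allylpalladium intermediate to a plain Heck triene; Diels–Alder dimerisation of the diene at the reaction temperature; poor facial selectivity. Fallback (known chemistry; sets out from 2 together with commercial 3,4,5-trimethoxybenzaldehyde and dimethyl succinate, and comes back at 19): Stobbe condensation of 3,4,5-trimethoxybenzaldehyde with dimethyl succinate (KOtBu, tBuOH, reflux) should give (E)-3-(methoxycarbonyl)-4-(3,4,5-trimethoxyphenyl)but-3-enoic acid F1. Rhodium-catalysed asymmetric hydrogenation ([Rh(cod)2]BF4 with a chiral DuPhos- or DIOP-type bisphosphine, antipode chosen for S; H2, MeOH, Et3N) should give (3S)-3-(methoxycarbonyl)-4-(3,4,5-trimethoxyphenyl)butanoic acid F2. Reduction of the ester group of its potassium salt with Ca(BH4)2 (from CaCl2 and NaBH4, EtOH), then aqueous HCl, should lactonise it to (S)-4-(3,4,5-trimethoxybenzyl)oxolan-2-one F3. Its lithium enolate (LiN(iPr)2, THF, −78 °C) adds to aldehyde 2 to give the aldol (4S)-3-[hydroxy(Ar1)methyl]-4-(3,4,5-trimethoxybenzyl)oxolan-2-one F4. Mesylation (MsCl, Et3N) gives the mesylate of the aldol F5, and DBU elimination gives 19, from which step 10 runs unchanged.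

Step 9. Processes at risk: reversible addition of the thiyl chain carrier to the electron-rich arylidene bond (E/Z scrambling or thiol adducts) and breakdown of the light- and heat-sensitive thiohydroxamate ester before the chain starts. Fallback (sets out from 17, comes back at 19): acid 17 is coupled with N-hydroxyphthalimide (N,N'-diisopropylcarbodiimide, CH2Cl2) to the N-(acyloxy)phthalimide of 17 F6. This is reduced thiol-free by nickel-catalysed reductive decarboxylation (NiCl2·6H2O and 4,4'-di-tert-butyl-2,2'-bipyridine as catalyst, Zn, PhSiH3, THF/DMF/iPrOH, 40 °C) to 19.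

Step 6. Processes at risk: bromine transfer from 10 to the carboxylate or base-induced self-condensation of 10, instead of substitution at its hindered carbon. Fallback (sets out from 8 and 9, comes back at 11): diazo transfer to malonate 9 (4-acetamidobenzenesulfonyl azide, DBU, MeCN) gives di-tert-butyl 2-diazomalonate F7. O–H insertion of the rhodium carbenoid generated from it with Rh2(OAc)4 (1 mol %, CH2Cl2, rt, slow addition of F7) into acid 8 gives 11 without bromide or base.

**Further compounds**
F1 | step 7 | (E)-3-(methoxycarbonyl)-4-(3,4,5-trimethoxyphenyl)but-3-enoic acid | COC(=O)/C(CC(=O)O)=C/c1cc(OC)c(OC)c(OC)c1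
F2 | step 7 | (3S)-3-(methoxycarbonyl)-4-(3,4,5-trimethoxyphenyl)butanoic acid | COC(=O)[C@H](CC(=O)O)Cc1cc(OC)c(OC)c(OC)c1
F3 | step 7 | (S)-4-(3,4,5-trimethoxybenzyl)oxolan-2-one | O=C1OC[C@H](C1)Cc1cc(OC)c(OC)c(OC)c1
F4 | step 7 | (4S)-3-{hydroxy[3,5-dimethoxy-4-(triisopropylsilyloxy)phenyl]methyl}-4-(3,4,5-trimethoxybenzyl)oxolan-2-one | COc1cc(C(O)C2C(=O)OC[C@H]2Cc2cc(OC)c(OC)c(OC)c2)cc(OC)c1O[Si](C(C)C)(C(C)C)C(C)C
F5 | step 7 | methanesulfonate of F4 | COc1cc(C(OS(C)(=O)=O)C2C(=O)OC[C@H]2Cc2cc(OC)c(OC)c(OC)c2)cc(OC)c1O[Si](C(C)C)(C(C)C)C(C)C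
F6 | step 9 | 1,3-dioxoisoindolin-2-yl ester of 17 | COc1cc(/C=C2/C(=O)OC(C(=O)ON3C(=O)c4ccccc4C3=O)[C@H]2Cc2cc(OC)c(OC)c(OC)c2)cc(OC)c1O[Si](C(C)C)(C(C)C)C(C)C
F7 | step 6 | di-tert-butyl 2-diazomalonate | CC(C)(C)OC(=O)C(=[N+]=[N-])C(=O)OC(C)(C)C
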